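The readings were computed for substances that don't exist, noise included.

Partner is conserved: each unit charged ends as target, goes to protic impurity, or stands free. One for one with the impurity is taken here as a guess, since no earlier run changes its charge.

| flask | substrate | partner | protic impurity | free catalyst | remark | time |
|---|---|---|---|---|---|---|
| Saturday's | 5.0 × 10⁻⁴ M | 0.50 mM | 0.15 mM | 1.9 µM | run made earlier |  |
| Wednesday's | 5.0 × 10⁻⁴ M | 0.50 mM | 0.15 mM | 5.8 µM | run made earlier |  |
| Friday's | 5.0 × 10⁻⁴ M | 0.47 mM | 0.15 mM | 5 µM | run made earlier |  |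
| delta | 3.0 × 10⁻⁴ M | 2.00 mM | 0.0400 mM | 5.0 µM |  | 2.5 min |
| gamma | 5.0 × 10⁻⁴ M | 0.500 mM | 0.150 mM | 5.0 µM |  | 2.5 min |
| theta | 2.5 × 10⁻⁴ M | 0.120 mM | 0.150 mM | 5.0 µM |  | 2.5 min |
| zeta | 1.2 × 10⁻⁴ M | 0.300 mM | 0.150 mM | 5.0 µM |  | 2.5 min |
| beta | 2.5 × 10⁻⁴ M | 0.500 mM | 0.0500 mM | 1.5 µM |  | 2.5 min |

| run | time / s | target / % |
|---|---|---|
| Saturday's | 10.0 | 1.4 |
| Saturday's | 20.0 | 2.7 |
| Saturday's | 40.0 | 9.6 |
| Saturday's | 60.0 | 16.8 |
| Saturday's | 80.0 | 21.9 |
| Saturday's | 120 | 31.1 |
| Wednesday's | 10.0 | 4.7 |
| Wednesday's | 20.0 | 12.2 |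
| Wednesday's | 40.0 | 26.1 |
| Wednesday's | 60.0 | 36.5 |
| Wednesday's | 80.0 | 43.7 |
| Wednesday's | 120 | 53.3 |
| Friday's | 10.0 | 3.8 |
| Friday's | 15.0 | 7.5 |
| Friday's | 30.0 | 16.6 |
| Friday's | 60.0 | 31.8 |
| Friday's | 120 | 48.0 |

(scatter of a reading: 0.5 percentage points)

- no earlier run changes the charge of protic impurity; that part of a forecast is a guess

- all flasks from highest to lowest amount of target, in percent of the substrate charged, at 2.5 min (delta / gamma / theta / zeta / beta)
- the same order at 20 min (delta / gamma / theta / zeta / beta)
- the amount of target, in percent of the substrate charged of the flask you put first, at 2.5 min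
- the amount of target, in percent of the substrate charged of the flask you put last, at 2.5 min

In gamma, 0.500 mM of partner less 0.150 mM of impurity, over 5.0 × 10⁻⁴ M of substrate, gives 70.0%. This is the cover: partner left after the impurity charge is served, per substrate charged. On that guess, a finish not bound by partner needs partner at least equal to substrate plus impurity, the line where the cover reaches the whole substrate charge. Gamma holds 0.500 mM against 0.650 mM, a cover below that line, so partner is its limiting reagent.

Saturday's and Wednesday's runs share a cover of 70.0%. At 120 s they read 31.1% and 53.3%, with 1.9 µM and 5.8 µM of free catalyst, and the cover holds no catalyst term. It therefore gives no figure at 2.5 min. It speaks for 20 min, ten times the time of the last reading of Wednesday's run.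

Delta has 653%, beta 180%, zeta 125% and theta −12.0%. In theta, partner stands below the impurity charge, so target there comes from a race and the cover gives no yield. Ranked by cover, the order expected at 20 min is delta, beta, zeta, gamma, theta, with gamma expected near its cover.

The forecast gives delta > gamma > zeta > beta > theta at 2.5 min and delta > zeta > beta > gamma > theta at 20 min, with 99% first and 11% last, and says of the impurity “perhaps half its charge”, which differs from the one for one taken here.

The flasks give delta > gamma > zeta > beta > theta at 2.5 min, with 93.2% first and 13.5% last, and delta > beta > zeta > gamma > theta at 20 min.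

    free catalyst + open intermediate ⇌ catalyst intermediate (K = 710 L mol⁻¹, k = 20000 L mol⁻¹ s⁻¹)
    partner + catalyst intermediate → free catalyst + target (k = 38000 L mol⁻¹ s⁻¹)
    partner + protic impurity → quenched reagent (k = 180 L mol⁻¹ s⁻¹)
    2 free catalyst ⇌ resting dimer, settled at all times (K = 95000 L mol⁻¹)
    substrate + free catalyst ⇌ free catalyst + open intermediate (K = 1.20, k = 17000 L mol⁻¹ s⁻¹)

Gamma stands at 70.0% at 20 min, against its cover of 70.0%. At 25.0 min gamma's partner is at 0% of its charge, with substrate at 13.6% and open intermediate at 16.3% of the substrate charged. A neighbour of theta, charged with 4.8 × 10⁻⁴ M of partner, has a cover of 132%, above the line. At 2.50 min that neighbour holds 64.8% of target, in percent of the substrate charged, and its impurity is down to 0.122% of its charge. That neighbour's free partner, 0.168 mM, is more than the 0.0879 mM standing as substrate and open intermediate.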